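**Plan**
- Retrosynthetic cuts, in order: C14–C15 of the butenolide (ring C, last C–C bond); C13–C16 (alkoxymethyl anion on a C13 amide); C2–O (enolate hydroxylation); C4–C5 and C9–C10 (rings A and B, one polyene bicyclization of an epoxy-triene); the C3/C4 epoxide and C18–O; C11–C12 (allylation of an acetate enolate).
- Forward: the open chain is built and epoxidized first; rings A and B form together in a titanocene radical bicyclization that also leaves the 8(17)-methylene; ring A is then taken to the 2,3-diol; ring C is closed last.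
- Stereochemistry: C3 comes from the Sharpless epoxidation; C4, C5, C9 and C10 follow from the chair–chair cyclization of the E,E-triene relative to C3; C2 is set by enolate hydroxylation anti to the axial methyls on C10 and C4; C3 is re-set by axial hydride delivery.
- Enabling feature: in ring C the carbonyl carbon C15 sits on the ring oxygen, two atoms from C13 (C13–C16–O–C15), and C14 is a vinylic CH on C13. A carbene at C14, made from a C13 ketone, therefore finds a C15–H bond in the 1,5 position. C15 is carried as an orthoformate so that insertion gives the lactone oxidation level directly; its two methoxy groups leave in the last step with the silyl groups.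

Key step: step 13

Remark: bicyclic compounds are named on the ent-labdane skeleton (C20 = methyl on C10; H-5, H-9, O-2 and C18, the CH2O carbon on C4, lie on the face opposite C20; O-3, the C4 methyl C19 and the C9 chain lie on the C20 face); the SMILES define each structure, and (tributylstannyl)methanol 15 is taken as a catalogue reagent.

**Step 1**
Reactants: 1 (2E,6E)-farnesyl bromide; 2 ethyl acetate
Product: 4 ethyl (4E,8E)-5,9,13-trimethyltetradeca-4,8,12-trienoate, via lithium enolate 3 (not isolated)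
Conditions: LiN(iPr)2, THF, −78 °C; then 1, DMPU, −78 → 0 °C
Reagents that add atoms: none
Why: Alkylation of the lithium ester enolate by SN2 displacement at the primary allylic bromide forms C11–C12 and leaves both E-alkenes untouched.

**Step 2**
Reactants: 4 ethyl (4E,8E)-5,9,13-trimethyltetradeca-4,8,12-trienoate
Product: 5 ethyl (4E,8E,12E)-14-hydroxy-5,9,13-trimethyltetradeca-4,8,12-trienoate
Conditions: SeO2 (0.1 equiv), t-BuOOH, salicylic acid (0.1 equiv), CH2Cl2, rt
Reagents that add atoms: tert-butyl hydroperoxide, CC(C)(C)OO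
Why: Catalytic SeO2 allylic oxidation (ene reaction, then 2,3-sigmatropic shift) should pick the terminal, least hindered trisubstituted alkene and hydroxylate its E-methyl group, which fixes the E-allylic alcohol needed for C18.

**Step 3**
Reactants: 5 ethyl (4E,8E,12E)-14-hydroxy-5,9,13-trimethyltetradeca-4,8,12-trienoate
Product: 6 ethyl (4E,8E)-11-[(2R,3R)-3-(hydroxymethyl)-3-methyloxiran-2-yl]-5,9-dimethylundeca-4,8-dienoate
Conditions: Ti(OiPr)4 (0.1 equiv), D-(−)-diisopropyl tartrate (0.12 equiv), t-BuOOH, 4 Å molecular sieves, CH2Cl2, −20 °C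
Reagents that add atoms: tert-butyl hydroperoxide, CC(C)(C)OO
Why: Sharpless asymmetric epoxidation of the E-allylic alcohol with the D-(−)-tartrate should give the (2R,3R)-epoxide, whose CH carbon becomes C3 and fixes the absolute configuration of the whole ent-series.

**Step 4**
Reactants: 6 ethyl (4E,8E)-11-[(2R,3R)-3-(hydroxymethyl)-3-methyloxiran-2-yl]-5,9-dimethylundeca-4,8-dienoate
Product: 7 ethyl (4E,8E)-11-[(2R,3R)-3-(tert-butyldimethylsilyloxymethyl)-3-methyloxiran-2-yl]-5,9-dimethylundeca-4,8-dienoate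
Conditions: TBSCl, imidazole, DMF, 0 °C → rt
Reagents that add atoms: tert-butyldimethylsilyl chloride, CC(C)(C)[Si](C)(C)Cl
Why: Silylation of the primary alcohol keeps its titanium alkoxide from diverting the epoxide opening and supplies the bulky C4 substituent used for control in step 5.

**Step 5**
Reactants: 7 ethyl (4E,8E)-11-[(2R,3R)-3-(tert-butyldimethylsilyloxymethyl)-3-methyloxiran-2-yl]-5,9-dimethylundeca-4,8-dienoate
Product: 8 ethyl ent-18-(tert-butyldimethylsilyloxy)-3β-hydroxy-14,15,16-trinorlabd-8(17)-en-13-oate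
Conditions: Cp2TiCl2 (2.2 equiv), Mn dust, THF, rt, slow addition of 7; then 1 M HCl
Reagents that add atoms: none
Why: Reductive epoxide opening by Cp2TiCl (trivalent titanium; Nugent–RajanBabu reaction) gives the tertiary C4 radical, which should close rings A and B by two 6-endo-trig radical cyclizations through a chair–chair transition state (titanoxy group and the larger silyloxymethyl group equatorial, the E-alkenes giving the trans ring fusion, the anti C20/H-9 relation and the equatorial C9 chain), after which the tertiary C8 radical is trapped by a second Cp2TiCl and loses β-hydride from C17 to leave the exocyclic alkene.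

**Step 6**
Reactants: 8 ethyl ent-18-(tert-butyldimethylsilyloxy)-3β-hydroxy-14,15,16-trinorlabd-8(17)-en-13-oate
Product: 9 ethyl ent-18-(tert-butyldimethylsilyloxy)-3-oxo-14,15,16-trinorlabd-8(17)-en-13-oate
Conditions: Dess–Martin periodinane, CH2Cl2, rt
Reagents that add atoms: none
Why: Dess–Martin oxidation turns the secondary alcohol into the C3 ketone without acid or base, so the silyl ether, the ester and the exocyclic alkene are kept.

**Step 7**
Reactants: 9 ethyl ent-18-(tert-butyldimethylsilyloxy)-3-oxo-14,15,16-trinorlabd-8(17)-en-13-oate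
Product: 11 ethyl ent-18-(tert-butyldimethylsilyloxy)-2α-hydroxy-3-oxo-14,15,16-trinorlabd-8(17)-en-13-oate, via potassium enolate 10 (not isolated)
Conditions: KN(SiMe3)2 (1.1 equiv), THF, −78 °C; then 2-(phenylsulfonyl)-3-phenyloxaziridine, −78 °C; AcOH
Reagents that add atoms: 2-(phenylsulfonyl)-3-phenyloxaziridine, O=S(=O)(c1ccccc1)N1OC1c1ccccc1
Why: Enolate hydroxylation with an N-sulfonyloxaziridine: the ketone is deprotonated at C2 (C4 is quaternary, the ester is less acidic) and oxygen should be delivered to the face away from the axial methyl groups on C10 and C4, giving the equatorial 2-hydroxyl.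

**Step 8**
Reactants: 11 ethyl ent-18-(tert-butyldimethylsilyloxy)-2α-hydroxy-3-oxo-14,15,16-trinorlabd-8(17)-en-13-oate
Product: 12 ethyl ent-18-(tert-butyldimethylsilyloxy)-2α,3β-dihydroxy-14,15,16-trinorlabd-8(17)-en-13-oate
Conditions: NaBH4, EtOH, 0 °C
Reagents that add atoms: none
Why: NaBH4 should add hydride axially, from the face away from the axial C4 and C10 methyl groups, to give the equatorial 3-hydroxyl trans to O-2, while the ester is not reduced.

**Step 9**
Reactants: 12 ethyl ent-18-(tert-butyldimethylsilyloxy)-2α,3β-dihydroxy-14,15,16-trinorlabd-8(17)-en-13-oate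
Product: 13 ethyl ent-2α,3β,18-tris(tert-butyldimethylsilyloxy)-14,15,16-trinorlabd-8(17)-en-13-oate
Conditions: TBSOTf, 2,6-lutidine, CH2Cl2, 0 °C → rt
Reagents that add atoms: tert-butyldimethylsilyl trifluoromethanesulfonate, CC(C)(C)[Si](C)(C)OS(=O)(=O)C(F)(F)F
Why: Silylation with the silyl triflate caps the hindered trans-diol so that the organolithium steps meet no acidic hydrogen.

**Step 10**
Reactants: 13 ethyl ent-2α,3β,18-tris(tert-butyldimethylsilyloxy)-14,15,16-trinorlabd-8(17)-en-13-oate
Product: 14 ent-2α,3β,18-tris(tert-butyldimethylsilyloxy)-N-methoxy-N-methyl-14,15,16-trinorlabd-8(17)-en-13-amide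
Conditions: MeNH(OMe)·HCl, i-PrMgCl, THF, −20 → 0 °C
Reagents that add atoms: N,O-dimethylhydroxylamine hydrochloride, CNOC.Cl
Why: Weinreb amide formation from the ester with the chloromagnesium amide of N,O-dimethylhydroxylamine prepares C13 for a single addition of a carbanion.

**Step 11**
Reactants: 15 (tributylstannyl)methanol
Product: 16 tributyl[(dimethoxymethoxy)methyl]stannane
Conditions: HC(OMe)3 (solvent), pyridinium p-toluenesulfonate (cat.), 40 °C, MeOH distilled off; Et3N, evaporation
Reagents that add atoms: trimethyl orthoformate, COC(OC)OC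
Why: Acid-catalysed ortho ester exchange replaces one methoxy group by the primary alcohol and so places the future C15 on the future ring oxygen at the carboxyl oxidation level, with one C–H bond left.

**Step 12**
Reactants: 16 tributyl[(dimethoxymethoxy)methyl]stannane; 14 ent-2α,3β,18-tris(tert-butyldimethylsilyloxy)-N-methoxy-N-methyl-14,15,16-trinorlabd-8(17)-en-13-amide
Product: 18 ent-2α,3β,18-tris(tert-butyldimethylsilyloxy)-16-(dimethoxymethoxy)-14,15-dinorlabd-8(17)-en-13-one, via alkoxymethyllithium 17 (not isolated)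
Conditions: 16, n-BuLi, THF, −78 °C; then 14, −78 → −40 °C; pH 7 phosphate buffer
Reagents that add atoms: none
Why: Tin–lithium exchange gives the α-alkoxymethyllithium, which should add once to the Weinreb amide through the chelated tetrahedral intermediate to form the C13–C16 bond, the ortho ester being inert to organolithiums at −78 °C.

**Step 13**
Reactants: 18 ent-2α,3β,18-tris(tert-butyldimethylsilyloxy)-16-(dimethoxymethoxy)-14,15-dinorlabd-8(17)-en-13-one
Product: 21 ent-2α,3β,18-tris(tert-butyldimethylsilyloxy)-15,15-dimethoxy-15,16-epoxylabda-8(17),13-diene, via diazoalkene 19 (not isolated), via alkylidene carbene 20 (not isolated)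
Conditions: Me3SiCHN2, n-BuLi, THF, −78 °C; then 18, −78 → 0 °C; NaHCO3 (aq)
Reagents that add atoms: trimethylsilyldiazomethane, C[Si](C)(C)C=[N+]=[N-]
Why: Proposed new method: lithiated trimethylsilyldiazomethane adds to the C13 ketone and Peterson-type loss of Me3SiOLi gives diazoalkene 19, which loses N2 to the singlet alkylidene carbene 20 (Colvin-type sequence); the empty orbital on C14 (the former diazomethane carbon) then takes up the hydride-like C15–H bond of the orthoformate, which is held 1,5 to it through C13–C16–O, and the C14–C15 bond forms in the same event. The closest known reaction type is the 1,5 C–H insertion of alkylidene carbenes next to ether and acetal oxygen (2,5-dihydrofurans from α-alkoxy ketones, spiroketals from anomeric C–H bonds); an orthoformate C–H has not been used, but with three oxygen lone pairs it is the best hydride donor of this family, so insertion should be at least as fast. The 2,5-dihydrofuran ring closes in a 1,5 sense through a five-membered transition state (C14–C13–C16–O–C15); it is an insertion into a σ bond, so no Baldwin class applies. No stereocentre is formed (C15 carries two equal methoxy groups), and C2, C3, C4, C5, C9 and C10 are not touched under the basic aprotic conditions. The step needs site selectivity over the only other 1,5-related C–H bond (the tertiary allylic C9–H, which would give a spiro-cyclopentene), over 1,2-shift to an alkyne and over attack of a methoxy oxygen on the carbene: C9–H is buried next to the quaternary C10, alkyl groups migrate slowly in alkylidene carbenes, and the six-membered oxonium ylide is slower than the five-membered insertion.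

**Step 14**
Reactants: 21 ent-2α,3β,18-tris(tert-butyldimethylsilyloxy)-15,15-dimethoxy-15,16-epoxylabda-8(17),13-diene
Product: 23 ent-2α,3β,18-trihydroxylabda-8(17),13-dien-15,16-olide (target), via silylated butenolide 22 (not isolated)
Conditions: 48% aq. HF, MeCN, 0 °C → rt
Reagents that add atoms: water, O
Why: Aqueous acid should hydrolyse the ortho ester to the lactone through the dialkoxycarbenium ion and HF then cleaves the three silyl ethers, conditions that the butenolide and the exocyclic alkene tolerate.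

**Compound list**
1 | (2E,6E)-farnesyl bromide | CC(C)=CCC/C(C)=C/CC/C(C)=C/CBr | starting material
2 | ethyl acetate | CC(=O)OCC | starting material
3 | lithium enolate of ethyl acetate | C=C([O-])OCC.[Li+] | intermediate
4 | ethyl (4E,8E)-5,9,13-trimethyltetradeca-4,8,12-trienoate | CC(C)=CCC/C(C)=C/CC/C(C)=C/CCC(=O)OCC | intermediate
5 | ethyl (4E,8E,12E)-14-hydroxy-5,9,13-trimethyltetradeca-4,8,12-trienoate | OC/C(C)=C/CC/C(C)=C/CC/C(C)=C/CCC(=O)OCC | intermediate
6 | ethyl (4E,8E)-11-[(2R,3R)-3-(hydroxymethyl)-3-methyloxiran-2-yl]-5,9-dimethylundeca-4,8-dienoate | OC[C@@]1(C)O[C@@H]1CC/C(C)=C/CC/C(C)=C/CCC(=O)OCC | intermediate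
7 | ethyl (4E,8E)-11-[(2R,3R)-3-(tert-butyldimethylsilyloxymethyl)-3-methyloxiran-2-yl]-5,9-dimethylundeca-4,8-dienoate | CC(C)(C)[Si](C)(C)OC[C@@]1(C)O[C@@H]1CC/C(C)=C/CC/C(C)=C/CCC(=O)OCC | intermediate
8 | ethyl ent-18-(tert-butyldimethylsilyloxy)-3β-hydroxy-14,15,16-trinorlabd-8(17)-en-13-oate | C=C1CC[C@H]2[C@@](C)(CC[C@@H](O)[C@]2(C)CO[Si](C)(C)C(C)(C)C)[C@@H]1CCC(=O)OCC | intermediate
9 | ethyl ent-18-(tert-butyldimethylsilyloxy)-3-oxo-14,15,16-trinorlabd-8(17)-en-13-oate | C=C1CC[C@H]2[C@@](C)(CCC(=O)[C@]2(C)CO[Si](C)(C)C(C)(C)C)[C@@H]1CCC(=O)OCC | intermediate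
10 | potassium 2-en-3-olate of 9 | [K+].C=C1CC[C@H]2[C@@](C)(CC=C([O-])[C@]2(C)CO[Si](C)(C)C(C)(C)C)[C@@H]1CCC(=O)OCC | intermediate
11 | ethyl ent-18-(tert-butyldimethylsilyloxy)-2α-hydroxy-3-oxo-14,15,16-trinorlabd-8(17)-en-13-oate | C=C1CC[C@H]2[C@@](C)(C[C@H](O)C(=O)[C@]2(C)CO[Si](C)(C)C(C)(C)C)[C@@H]1CCC(=O)OCC | intermediate
12 | ethyl ent-18-(tert-butyldimethylsilyloxy)-2α,3β-dihydroxy-14,15,16-trinorlabd-8(17)-en-13-oate | C=C1CC[C@H]2[C@@](C)(C[C@H](O)[C@@H](O)[C@]2(C)CO[Si](C)(C)C(C)(C)C)[C@@H]1CCC(=O)OCC | intermediate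
13 | ethyl ent-2α,3β,18-tris(tert-butyldimethylsilyloxy)-14,15,16-trinorlabd-8(17)-en-13-oate | C=C1CC[C@H]2[C@@](C)(C[C@H](O[Si](C)(C)C(C)(C)C)[C@@H](O[Si](C)(C)C(C)(C)C)[C@]2(C)CO[Si](C)(C)C(C)(C)C)[C@@H]1CCC(=O)OCC | intermediate
14 | ent-2α,3β,18-tris(tert-butyldimethylsilyloxy)-N-methoxy-N-methyl-14,15,16-trinorlabd-8(17)-en-13-amide | C=C1CC[C@H]2[C@@](C)(C[C@H](O[Si](C)(C)C(C)(C)C)[C@@H](O[Si](C)(C)C(C)(C)C)[C@]2(C)CO[Si](C)(C)C(C)(C)C)[C@@H]1CCC(=O)N(C)OC | intermediate
15 | (tributylstannyl)methanol | CCCC[Sn](CCCC)(CCCC)CO | starting material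
16 | tributyl[(dimethoxymethoxy)methyl]stannane | CCCC[Sn](CCCC)(CCCC)COC(OC)OC | intermediate
17 | [(dimethoxymethoxy)methyl]lithium | [Li]COC(OC)OC | intermediate
18 | ent-2α,3β,18-tris(tert-butyldimethylsilyloxy)-16-(dimethoxymethoxy)-14,15-dinorlabd-8(17)-en-13-one | C=C1CC[C@H]2[C@@](C)(C[C@H](O[Si](C)(C)C(C)(C)C)[C@@H](O[Si](C)(C)C(C)(C)C)[C@]2(C)CO[Si](C)(C)C(C)(C)C)[C@@H]1CCC(=O)COC(OC)OC | intermediate
19 | ent-2α,3β,18-tris(tert-butyldimethylsilyloxy)-14-diazo-16-(dimethoxymethoxy)-15-norlabda-8(17),13-diene | C=C1CC[C@H]2[C@@](C)(C[C@H](O[Si](C)(C)C(C)(C)C)[C@@H](O[Si](C)(C)C(C)(C)C)[C@]2(C)CO[Si](C)(C)C(C)(C)C)[C@@H]1CCC(COC(OC)OC)=C=[N+]=[N-] | intermediate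
20 | ent-2α,3β,18-tris(tert-butyldimethylsilyloxy)-16-(dimethoxymethoxy)-15-norlabda-8(17),13-dien-14-ylidene | C=C1CC[C@H]2[C@@](C)(C[C@H](O[Si](C)(C)C(C)(C)C)[C@@H](O[Si](C)(C)C(C)(C)C)[C@]2(C)CO[Si](C)(C)C(C)(C)C)[C@@H]1CCC(COC(OC)OC)=[C] | intermediate
21 | ent-2α,3β,18-tris(tert-butyldimethylsilyloxy)-15,15-dimethoxy-15,16-epoxylabda-8(17),13-diene | C=C1CC[C@H]2[C@@](C)(C[C@H](O[Si](C)(C)C(C)(C)C)[C@@H](O[Si](C)(C)C(C)(C)C)[C@]2(C)CO[Si](C)(C)C(C)(C)C)[C@@H]1CCC1=CC(OC)(OC)OC1 | intermediate
22 | ent-2α,3β,18-tris(tert-butyldimethylsilyloxy)labda-8(17),13-dien-15,16-olide | C=C1CC[C@H]2[C@@](C)(C[C@H](O[Si](C)(C)C(C)(C)C)[C@@H](O[Si](C)(C)C(C)(C)C)[C@]2(C)CO[Si](C)(C)C(C)(C)C)[C@@H]1CCC1=CC(=O)OC1 | intermediate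
23 | ent-2α,3β,18-trihydroxylabda-8(17),13-dien-15,16-olide; 4-{2-[(1R,4aS,5S,6S,7S,8aS)-6,7-dihydroxy-5-(hydroxymethyl)-5,8a-dimethyl-2-methylidenedecahydronaphthalen-1-yl]ethyl}furan-2(5H)-one | C=C1CC[C@H]2[C@@](C)(C[C@H](O)[C@@H](O)[C@]2(C)CO)[C@@H]1CCC1=CC(=O)OC1 | target

**Count**
Total: 14 steps. Longest linear sequence: 13 steps (steps 1–10, 12, 13, 14); step 11 prepares the tin reagent.

**Steps most likely to fail**

Step 13. The carbene may be diverted: a methoxy oxygen may attack C14 to give an oxonium ylide, insertion may occur at C9–H, or 18 may be enolized instead of attacked. The fallback uses an acetal C–H bond, for which this insertion is established, and adds an oxidation. It sets out from 14 and returns at 22. (Methoxymethoxy)methyllithium, from commercial tributyl[(methoxymethoxy)methyl]stannane and n-BuLi, should add to 14 to give ent-2α,3β,18-tris(tert-butyldimethylsilyloxy)-16-(methoxymethoxy)-14,15-dinorlabd-8(17)-en-13-one F1. The same carbene generation (Me3SiCHN2, n-BuLi) should then insert into the O–CH2–O bond to give ent-2α,3β,18-tris(tert-butyldimethylsilyloxy)-15-methoxy-15,16-epoxylabda-8(17),13-diene F2 as both C15 epimers. Oxidation of this lactol ether at C15 with Jones reagent (CrO3, H2SO4, acetone, −10 °C, kept cold to outrun loss of methanol to the furan) should give 22, which is desilylated as in step 14.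

Step 5. The tertiary C4 radical rotates freely, so facial selection at C4 may be poor; termination after the first ring and loss of the exocyclic alkene position may also compete. The fallback sets C4 by polar enolate chemistry. It sets out from 9, carried through step 6 as a C4 epimer mixture, and returns to 9 as one epimer. Bu4NF should remove the silyl group to give ethyl ent-18-hydroxy-3-oxo-14,15,16-trinorlabd-8(17)-en-13-oate F3 and its C4 epimer, ethyl ent-19-hydroxy-3-oxo-14,15,16-trinorlabd-8(17)-en-13-oate F4. DBU in toluene should cause retro-aldol loss of formaldehyde from both, giving the single 4-monomethyl ketone with equatorial methyl, ethyl ent-3-oxo-14,15,16,19-tetranorlabd-8(17)-en-13-oate F5. Me3SiCl, NaI and Et3N in MeCN should give the more substituted silyl enol ether, ethyl ent-3-(trimethylsilyloxy)-14,15,16,19-tetranorlabda-3,8(17)-dien-13-oate F6. A Yb(OTf)3-catalysed Mukaiyama aldol with aqueous formaldehyde, entering anti to the axial C10 methyl, should return F3 alone, and TBSCl/imidazole then gives 9.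

Step 12. The lithium reagent 17 may undergo a 1,2-Wittig-type shift of the dimethoxymethyl group, or the ortho ester may be lost on work-up. The fallback installs the orthoformate last. It sets out from 14 and returns at 18. [(4-Methoxybenzyloxy)methyl]lithium, from tributyl[(4-methoxybenzyloxy)methyl]stannane and n-BuLi, should give ent-2α,3β,18-tris(tert-butyldimethylsilyloxy)-16-(4-methoxybenzyloxy)-14,15-dinorlabd-8(17)-en-13-one F7. DDQ in CH2Cl2/pH 7 buffer should free ent-2α,3β,18-tris(tert-butyldimethylsilyloxy)-16-hydroxy-14,15-dinorlabd-8(17)-en-13-one F8. O-Alkylation with dimethoxycarbenium tetrafluoroborate, (MeO)2CH+ BF4−, and 2,6-di-tert-butylpyridine in CH2Cl2 at −78 °C should give 18.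

**Further compounds**
F1 | step 13 | ent-2α,3β,18-tris(tert-butyldimethylsilyloxy)-16-(methoxymethoxy)-14,15-dinorlabd-8(17)-en-13-one | C=C1CC[C@H]2[C@@](C)(C[C@H](O[Si](C)(C)C(C)(C)C)[C@@H](O[Si](C)(C)C(C)(C)C)[C@]2(C)CO[Si](C)(C)C(C)(C)C)[C@@H]1CCC(=O)COCOC
F2 | step 13 | ent-2α,3β,18-tris(tert-butyldimethylsilyloxy)-15-methoxy-15,16-epoxylabda-8(17),13-diene (both C15 epimers) | C=C1CC[C@H]2[C@@](C)(C[C@H](O[Si](C)(C)C(C)(C)C)[C@@H](O[Si](C)(C)C(C)(C)C)[C@]2(C)CO[Si](C)(C)C(C)(C)C)[C@@H]1CCC1=CC(OC)OC1
F3 | step 5 | ethyl ent-18-hydroxy-3-oxo-14,15,16-trinorlabd-8(17)-en-13-oate | C=C1CC[C@H]2[C@@](C)(CCC(=O)[C@]2(C)CO)[C@@H]1CCC(=O)OCC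
F4 | step 5 | ethyl ent-19-hydroxy-3-oxo-14,15,16-trinorlabd-8(17)-en-13-oate (C4 epimer of F3) | C=C1CC[C@H]2[C@@](C)(CCC(=O)[C@@]2(C)CO)[C@@H]1CCC(=O)OCC
F5 | step 5 | ethyl ent-3-oxo-14,15,16,19-tetranorlabd-8(17)-en-13-oate (C4 methyl equatorial) | C=C1CC[C@H]2[C@@](C)(CCC(=O)[C@@H]2C)[C@@H]1CCC(=O)OCC
F6 | step 5 | ethyl ent-3-(trimethylsilyloxy)-14,15,16,19-tetranorlabda-3,8(17)-dien-13-oate | C=C1CC[C@H]2[C@@](C)(CCC(O[Si](C)(C)C)=C2C)[C@@H]1CCC(=O)OCC
F7 | step 12 | ent-2α,3β,18-tris(tert-butyldimethylsilyloxy)-16-(4-methoxybenzyloxy)-14,15-dinorlabd-8(17)-en-13-one | C=C1CC[C@H]2[C@@](C)(C[C@H](O[Si](C)(C)C(C)(C)C)[C@@H](O[Si](C)(C)C(C)(C)C)[C@]2(C)CO[Si](C)(C)C(C)(C)C)[C@@H]1CCC(=O)COCc1ccc(OC)cc1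
F8 | step 12 | ent-2α,3β,18-tris(tert-butyldimethylsilyloxy)-16-hydroxy-14,15-dinorlabd-8(17)-en-13-one | C=C1CC[C@H]2[C@@](C)(C[C@H](O[Si](C)(C)C(C)(C)C)[C@@H](O[Si](C)(C)C(C)(C)C)[C@]2(C)CO[Si](C)(C)C(C)(C)C)[C@@H]1CCC(=O)CO
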